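The route rests on the C4–C5 bond (eremophilane numbering: ring B is C1–C5/C10 and carries C3–O, C4–Me and C5–Me; ring A is C5–C10). C4 is the enolizable carbon next to a C3 carbonyl and C5 is the β-carbon of a C7 enone, so this bond is a Michael retron; C10, sp2 in the target, serves as a throw-away stereocentre that is free to racemize. One amine-catalysed intramolecular Michael addition closes ring B, forms C4–C5 and sets the cis vicinal methyl groups and the absolute configuration of a cis-decalin-3,7-dione. The precursor is racemic 3-methyl-4-(3-oxopentyl)cyclohex-2-enone. Ring A is then desaturated, oxygenated at C8 and fitted with both side chains.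

Key step: step 4

Convention: β is the face of the bicyclic core that carries the C5 methyl group, α the opposite face; core intermediates are named as 4,5-dimethyldecalins with eremophilane locants (octalin = one, hexalin = two ring double bonds); C11–C13 is the three-carbon unit on C7 (C12 = CH2, C13 = CH2O); TBS = tert-butyldimethylsilyl.
Assumption: the quinine-derived primary amine is taken to give the (4S,5R,10R) dione 9; if the sense of induction is the opposite, the quinidine-derived pseudo-enantiomer of the catalyst is used with no other change.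

Step 1
Reactants: 1 pent-1-en-3-one
Product: 3 2-ethyl-2-(2-iodoethyl)-1,3-dioxolane, via iodo silyl enol ether 2 (not isolated)
Conditions: NaI, Me3SiCl, MeCN, 0 °C to rt; then HOCH2CH2OH, rt
Reagents that add atoms: sodium iodide [Na+].[I-]; ethane-1,2-diol OCCO
Why: Conjugate addition of iodotrimethylsilane made in the flask, followed by ketalization of the silyl enol ether with the diol (one-pot β-iodo ketal formation from an enone), masks the ketone and supplies the alkylating agent; no stereocentre is formed.

Step 2
Reactants: 4 3-ethoxycyclohex-2-en-1-one; 3 2-ethyl-2-(2-iodoethyl)-1,3-dioxolane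
Product: 6 rac-3-ethoxy-6-[2-(2-ethyl-1,3-dioxolan-2-yl)ethyl]cyclohex-2-en-1-one, via lithium dienolate 5 (not isolated)
Conditions: LiN(i-Pr)2, THF, −78 °C; then 3, DMPU, −78 °C to rt
Reagents that add atoms: none
Why: Kinetic α′-deprotonation of the vinylogous ester and SN2 alkylation of the enolate with the primary iodide (Stork–Danheiser alkylation) attach the tether at the future C10, whose stereocentre is formed as the racemate on purpose.

Step 3
Reactants: 6 rac-3-ethoxy-6-[2-(2-ethyl-1,3-dioxolan-2-yl)ethyl]cyclohex-2-en-1-one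
Product: 8 rac-3-methyl-4-(3-oxopentyl)cyclohex-2-en-1-one, via tertiary allylic alcohol 7 (not isolated)
Conditions: MeLi, Et2O, −78 to 0 °C; then 2 M aq. HCl, THF, rt
Reagents that add atoms: methyllithium [Li]C; water O
Why: 1,2-Addition of methyllithium to the vinylogous ester and acid-mediated hydrolysis with loss of water (Stork–Danheiser enone transposition) should give the 3-methyl enone while the same acid unmasks the ethyl ketone; no stereocentre is set and C10 stays racemic.

Step 4
Reactants: 8 rac-3-methyl-4-(3-oxopentyl)cyclohex-2-en-1-one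
Product: 9 (4S,5R,10R)-4,5-dimethyl-cis-decalin-3,7-dione (C4–Me, C5–Me and C10–H all β)
Conditions: 9-amino-9-deoxy-epi-quinine (20 mol %), 2-fluorobenzoic acid (40 mol %), toluene, 50 °C
Reagents that add atoms: none
Why: Proposed new method: the primary amine condenses with the C7 carbonyl to an iminium ion that stays in equilibrium with its linear dienamine (γ-deprotonation at C10), so the two enantiomers of 8 interconvert, while the enol of the side-chain ketone (or its enamine with a second catalyst molecule) adds through C4 to C5 and hydrolysis releases 9; the closest known reactions are primary-amine iminium catalysis of conjugate additions to β-substituted cyclic enones and base-mediated Michael closures that give cis-decalindiones. Ring B closes in the 6-(enolendo)-exo-trig mode, and because the three-atom tether starts at C10 it can only reach the adjacent face of C5, which makes the fusion cis (C10–H cis to C5–Me). C5 is controlled by the catalyst, which takes the faster-cyclizing C10 enantiomer (the S enantiomer of 8) out of the racemizing pool in a dynamic kinetic resolution; C10 follows from C5 through the tether and is removed again in step 10. C4 is controlled by the chair-like transition state with axial bond formation on ring A, in which only the (Z)-enol places its methyl group equatorial on the new ring, the alternative being a 1,3-diaxial clash with C9, so C4–Me should end cis to C5–Me. The step needs enol regioselectivity, Michael rather than aldol reactivity and a configurationally stable C4 in the product: attack through C2 would close a four-membered ring, the possible aldol adducts are bridged ketols that revert, and the buffered medium is removed as soon as 8 is consumed.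

Step 5
Reactants: 9 (4S,5R,10R)-4,5-dimethyl-cis-decalin-3,7-dione
Product: 10 7,7-ethylenedioxy-4β,5β-dimethyl-cis-decalin-3-one (C7 mono-dioxolane of 9)
Conditions: (Me3SiOCH2)2 (1.05 equiv), Me3SiOTf (5 mol %), CH2Cl2, −78 to −40 °C; pyridine quench
Reagents that add atoms: 1,2-bis(trimethylsilyloxy)ethane C[Si](C)(C)OCCO[Si](C)(C)C
Why: Kinetic ketalization under silyl triflate catalysis should select the C7 carbonyl, which lies between two methylene groups, over the C3 carbonyl, which carries the α-methyl group next to quaternary C5, and the cold aprotic conditions leave the epimerizable C4 untouched.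

Step 6
Reactants: 10 7,7-ethylenedioxy-4β,5β-dimethyl-cis-decalin-3-one
Product: 11 7,7-ethylenedioxy-4β,5β-dimethyl-cis-decalin-3β-ol (hydroxyl cis to both methyl groups)
Conditions: Li[HB(s-Bu)3], THF, −78 °C; then H2O
Reagents that add atoms: none
Why: Bulky-hydride reduction of a cyclohexanone: the trialkylborohydride avoids the β face, which the syn-axial C5 methyl screens in the reactive chair, and attacks C3 from the α face, which should give the 3β-alcohol, the epimer that the invertive esterification of step 24 requires.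

Step 7
Reactants: 11 7,7-ethylenedioxy-4β,5β-dimethyl-cis-decalin-3β-ol
Product: 12 3β-TBSO-7,7-ethylenedioxy-4β,5β-dimethyl-cis-decalin
Conditions: t-BuMe2SiOTf, 2,6-lutidine, CH2Cl2, −78 to 0 °C
Reagents that add atoms: tert-butyldimethylsilyl trifluoromethanesulfonate CC(C)(C)[Si](C)(C)OS(=O)(=O)C(F)(F)F
Why: Silylation of a hindered secondary alcohol with the silyl triflate installs an ether that tolerates the enolate, hydride, organolithium, peroxide and quinone steps that follow.

Step 8
Reactants: 12 3β-TBSO-7,7-ethylenedioxy-4β,5β-dimethyl-cis-decalin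
Product: 13 3β-TBSO-4β,5β-dimethyl-cis-decalin-7-one
Conditions: pyridinium p-toluenesulfonate (cat.), acetone/H2O, 50 °C
Reagents that add atoms: water O
Why: Mild acid-catalysed ketal hydrolysis frees the C7 ketone while the hindered secondary silyl ether is expected to survive.

Step 9
Reactants: 13 3β-TBSO-4β,5β-dimethyl-cis-decalin-7-one
Product: 15 3β-TBSO-4β,5β-dimethyl-10β-H-Δ8-octalin-7-one (cis-fused enone), via trimethylsilyl enol ether 14 (not isolated)
Conditions: LiN(i-Pr)2, Me3SiCl, THF, −78 °C; then Pd(OAc)2 (1.05 equiv), MeCN, rt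
Reagents that add atoms: none
Why: Saegusa–Ito oxidation: kinetic deprotonation goes to C8 because C6 is neopentylic, and palladium diacetate dehydrogenates the silyl enol ether to the C8=C9 enone.

Step 10
Reactants: 15 3β-TBSO-4β,5β-dimethyl-10β-H-Δ8-octalin-7-one
Product: 16 3β-TBSO-4β,5β-dimethyl-Δ8,Δ10(1)-hexalin-7-one (linear dienone, C10 now sp2)
Conditions: chloranil, t-BuOH, reflux
Reagents that add atoms: none
Why: Quinone dehydrogenation of an enone through its extended dienol (the classical conversion of a steroidal 4-en-3-one into the 4,6-dien-3-one) removes the C10 and C1 hydrogens, the cross-conjugated alternative being impossible at quaternary C5; this erases C10 and flattens ring A with the C5 methyl axial.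

Step 11
Reactants: 16 3β-TBSO-4β,5β-dimethyl-Δ8,Δ10(1)-hexalin-7-one
Product: 17 3β-TBSO-4β,5β-dimethyl-Δ8,Δ10(1)-hexalin-7β-ol
Conditions: i-Bu2AlH, CH2Cl2, −78 °C; then aq. KNaC4H4O6
Reagents that add atoms: none
Why: 1,2-Reduction of the dienone with a hindered aluminium hydride should occur anti to the axial C5 methyl (α face) and give the pseudo-axial 7β allylic alcohol, which serves only to direct the next step.

Step 12
Reactants: 17 3β-TBSO-4β,5β-dimethyl-Δ8,Δ10(1)-hexalin-7β-ol
Product: 18 8β,9β-epoxy-3β-TBSO-4β,5β-dimethyl-Δ10(1)-octalin-7β-ol (epoxide cis to the hydroxyl)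
Conditions: VO(acac)2 (5 mol %), t-BuOOH, CH2Cl2, 0 °C
Reagents that add atoms: tert-butyl hydroperoxide CC(C)(C)OO
Why: Hydroxyl-directed vanadium-catalysed epoxidation delivers oxygen only to the allylic C8=C9 bond and on the face of the pseudo-axial C7 hydroxyl, so C8 and C9 are set by C7 and no second allylic alkene competes at this stage.

Step 13
Reactants: 18 8β,9β-epoxy-3β-TBSO-4β,5β-dimethyl-Δ10(1)-octalin-7β-ol
Product: 19 8β,9β-epoxy-3β-TBSO-4β,5β-dimethyl-Δ10(1)-octalin-7-one
Conditions: Dess–Martin periodinane, pyridine, CH2Cl2, 0 °C to rt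
Reagents that add atoms: none
Why: Dess–Martin oxidation of the secondary alcohol under buffered conditions returns the C7 ketone as an α,β-epoxy ketone without opening the vinyl epoxide.

Step 14
Reactants: 20 2-bromoprop-2-en-1-ol
Product: 21 [(2-bromoprop-2-en-1-yl)oxy](tert-butyl)dimethylsilane
Conditions: t-BuMe2SiCl, imidazole, CH2Cl2, rt
Reagents that add atoms: tert-butyldimethylsilyl chloride CC(C)(C)[Si](C)(C)Cl
Why: Standard silylation of a primary allylic alcohol protects C13–OH for the halogen–lithium exchange.

Step 15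
Reactants: 21 [(2-bromoprop-2-en-1-yl)oxy](tert-butyl)dimethylsilane; 19 8β,9β-epoxy-3β-TBSO-4β,5β-dimethyl-Δ10(1)-octalin-7-one
Product: 23 8β,9β-epoxy-3β,13-bis(TBSO)eremophila-1(10),11(12)-dien-7β-ol, via alkenyllithium 22 (not isolated)
Conditions: 21, t-BuLi (2 equiv), Et2O, −78 °C; then 19, THF, −78 °C; then H2O
Reagents that add atoms: none
Why: Bromine–lithium exchange and 1,2-addition of the alkenyllithium to the ketone: the nucleophile should approach from the α face, anti to both the axial C5 methyl and the epoxide oxygen, which sets C7 with the hydroxyl β (cis to the C5 methyl) as in the target.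

Step 16
Reactants: 23 8β,9β-epoxy-3β,13-bis(TBSO)eremophila-1(10),11(12)-dien-7β-ol
Product: 24 3β,13-bis(TBSO)-7β-hydroxyeremophila-1(10),11(12)-dien-8-one
Conditions: Pd(PPh3)4 (5 mol %), THF, rt to 50 °C
Reagents that add atoms: none
Why: Isomerization of a 1,3-diene monoepoxide by zerovalent palladium: ionization at allylic C9 gives a π-allyl palladium alkoxide that should collapse by 1,2-hydride shift from C8 to the β,γ-unsaturated ketone, which places the carbonyl at C8 under neutral conditions and erases the C8 and C9 stereocentres.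

Step 17
Reactants: 24 3β,13-bis(TBSO)-7β-hydroxyeremophila-1(10),11(12)-dien-8-one
Product: 25 3β,13-bis(TBSO)-7β-hydroxyeremophila-1,9,11(12)-trien-8-one
Conditions: DDQ, 1,4-dioxane, rt
Reagents that add atoms: none
Why: DDQ dehydrogenation of a β,γ-unsaturated ketone through its dienol (hydride abstraction from C2) should give the linear 1,9-dien-8-one, and because C7 is quaternary no other dehydrogenation mode is open.

Step 18
Reactants: 25 3β,13-bis(TBSO)-7β-hydroxyeremophila-1,9,11(12)-trien-8-one
Product: 26 3β,7β,13-trihydroxyeremophila-1,9,11(12)-trien-8-one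
Conditions: HF·pyridine, pyridine, THF, 0 °C to rt
Reagents that add atoms: none
Why: Fluoride cleavage of both silyl ethers under buffered, non-basic conditions spares the tertiary α-ketol and the dienone.

Step 19
Reactants: 26 3β,7β,13-trihydroxyeremophila-1,9,11(12)-trien-8-one
Product: 27 13-acetoxy-3β,7β-dihydroxyeremophila-1,9,11(12)-trien-8-one
Conditions: Ac2O (1.1 equiv), 2,4,6-collidine, CH2Cl2, −20 °C
Reagents that add atoms: acetic anhydride CC(=O)OC(C)=O
Why: Chemoselective acylation: the primary allylic hydroxyl should react far faster than the hindered secondary C3 hydroxyl and the tertiary C7 hydroxyl.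

Step 20
Reactants: 28 (R)-2-methylbutanoic acid
Product: 29 (R)-2-methylbutan-1-ol
Conditions: LiAlH4, Et2O, 0 °C to rt; then H2O
Reagents that add atoms: none
Why: Hydride reduction of the carboxylic acid leaves the α-stereocentre untouched.

Step 21
Reactants: 29 (R)-2-methylbutan-1-ol
Product: 31 (E,4R)-2,4-dimethylhex-2-enal, via (R)-2-methylbutanal 30 (not isolated)
Conditions: TEMPO (cat.), KBr (cat.), NaOCl, aq. NaHCO3, CH2Cl2, 0 °C; then Ph3P=C(CH3)CHO, CH2Cl2, 40 °C
Reagents that add atoms: 2-(triphenylphosphoranylidene)propanal CC(C=O)=P(c1ccccc1)(c1ccccc1)c1ccccc1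
Why: Nitroxyl-catalysed hypochlorite oxidation gives the configurationally labile aldehyde, which is used at once in a Wittig reaction with the stabilized formyl ylide to give the (E)-enal, the stereocentre being carried over from 28.

Step 22
Reactants: 31 (E,4R)-2,4-dimethylhex-2-enal
Product: 32 ethyl (2E,4E,6R)-4,6-dimethylocta-2,4-dienoate
Conditions: Ph3P=CHCO2Et, toluene, 80 °C
Reagents that add atoms: ethyl 2-(triphenylphosphoranylidene)acetate CCOC(=O)C=P(c1ccccc1)(c1ccccc1)c1ccccc1
Why: Wittig reaction with the stabilized ester ylide under neutral conditions extends the enal to the (2E,4E)-dienoate without exposing the γ-stereocentre to base.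

Step 23
Reactants: 32 ethyl (2E,4E,6R)-4,6-dimethylocta-2,4-dienoate
Product: 33 (2E,4E,6R)-4,6-dimethylocta-2,4-dienoic acid
Conditions: LiOH, THF/MeOH/H2O, rt; then aq. HCl
Reagents that add atoms: lithium hydroxide [Li+].[OH-]
Why: Saponification of the ethyl ester; the remote allylic stereocentre is not acidic enough to epimerize under these conditions.

Step 24
Reactants: 27 13-acetoxy-3β,7β-dihydroxyeremophila-1,9,11(12)-trien-8-one; 33 (2E,4E,6R)-4,6-dimethylocta-2,4-dienoic acid
Product: 34 (3S,4S,5S,7S)-13-acetoxy-7-hydroxy-8-oxoeremophila-1,9,11(12)-trien-3-yl (2E,4E,6R)-4,6-dimethylocta-2,4-dienoate (CNP0160850.1; 3α-acyloxy, 7β-hydroxy)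
Conditions: PPh3, DIAD, toluene, 0 °C to rt
Reagents that add atoms: none
Why: Mitsunobu esterification: SN2 displacement of the allylic alkoxyphosphonium ion by the carboxylate should invert C3 from β to α, placing the acyloxy group trans to the C4 methyl, while the tertiary C7 hydroxyl does not react.

Compound list
1 | pent-1-en-3-one | CCC(=O)C=C | starting material
2 | (Z)-1-iodo-3-(trimethylsilyloxy)pent-2-ene | CC/C(O[Si](C)(C)C)=C/CI | intermediate (not isolated)
3 | 2-ethyl-2-(2-iodoethyl)-1,3-dioxolane | CCC1(CCI)OCCO1 | intermediate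
4 | 3-ethoxycyclohex-2-en-1-one | CCOC1=CC(=O)CCC1 | starting material
5 | lithium 5-ethoxycyclohexa-1,5-dien-1-olate (kinetic enolate of 4) | [Li+].[O-]C1=CCCC(OCC)=C1 | intermediate (not isolated)
6 | rac-3-ethoxy-6-[2-(2-ethyl-1,3-dioxolan-2-yl)ethyl]cyclohex-2-en-1-one | CCOC1=CC(=O)C(CCC2(CC)OCCO2)CC1 | intermediate
7 | 3-ethoxy-6-[2-(2-ethyl-1,3-dioxolan-2-yl)ethyl]-1-methylcyclohex-2-en-1-ol (racemic, both diastereomers) | CCOC1=CC(C)(O)C(CCC2(CC)OCCO2)CC1 | intermediate (not isolated)
8 | rac-3-methyl-4-(3-oxopentyl)cyclohex-2-en-1-one | CCC(=O)CCC1CCC(=O)C=C1C | intermediate (precursor of the key step)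
9 | (4S,5R,10R)-4,5-dimethyl-cis-decalin-3,7-dione | O=C1C[C@]2(C)[C@H](CC1)CCC(=O)[C@H]2C | intermediate (product of the key step)
10 | 7,7-ethylenedioxy-4β,5β-dimethyl-cis-decalin-3-one | O1CCOC12C[C@]3(C)[C@H](CC2)CCC(=O)[C@H]3C | intermediate
11 | 7,7-ethylenedioxy-4β,5β-dimethyl-cis-decalin-3β-ol | O1CCOC12C[C@]3(C)[C@H](CC2)CC[C@@H](O)[C@H]3C | intermediate
12 | 3β-TBSO-7,7-ethylenedioxy-4β,5β-dimethyl-cis-decalin | O1CCOC12C[C@]3(C)[C@H](CC2)CC[C@@H](O[Si](C)(C)C(C)(C)C)[C@H]3C | intermediate
13 | 3β-TBSO-4β,5β-dimethyl-cis-decalin-7-one | O=C1C[C@]2(C)[C@H](CC1)CC[C@@H](O[Si](C)(C)C(C)(C)C)[C@H]2C | intermediate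
14 | 3β-TBSO-4β,5β-dimethyl-7-(trimethylsilyloxy)-10β-H-Δ7-octalin | C[Si](C)(C)OC=1C[C@]2(C)[C@H](CC=1)CC[C@@H](O[Si](C)(C)C(C)(C)C)[C@H]2C | intermediate (not isolated)
15 | 3β-TBSO-4β,5β-dimethyl-10β-H-Δ8-octalin-7-one | O=C1C[C@]2(C)[C@H](C=C1)CC[C@@H](O[Si](C)(C)C(C)(C)C)[C@H]2C | intermediate
16 | 3β-TBSO-4β,5β-dimethyl-Δ8,Δ10(1)-hexalin-7-one | O=C1C[C@]2(C)C(C=C1)=CC[C@@H](O[Si](C)(C)C(C)(C)C)[C@H]2C | intermediate
17 | 3β-TBSO-4β,5β-dimethyl-Δ8,Δ10(1)-hexalin-7β-ol | O[C@@H]1C[C@]2(C)C(C=C1)=CC[C@@H](O[Si](C)(C)C(C)(C)C)[C@H]2C | intermediate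
18 | 8β,9β-epoxy-3β-TBSO-4β,5β-dimethyl-Δ10(1)-octalin-7β-ol | O[C@@H]1C[C@]2(C)C([C@@H]3O[C@@H]31)=CC[C@@H](O[Si](C)(C)C(C)(C)C)[C@H]2C | intermediate
19 | 8β,9β-epoxy-3β-TBSO-4β,5β-dimethyl-Δ10(1)-octalin-7-one | O=C1C[C@]2(C)C([C@@H]3O[C@@H]31)=CC[C@@H](O[Si](C)(C)C(C)(C)C)[C@H]2C | intermediate
20 | 2-bromoprop-2-en-1-ol | OCC(Br)=C | starting material
21 | [(2-bromoprop-2-en-1-yl)oxy](tert-butyl)dimethylsilane | C=C(Br)CO[Si](C)(C)C(C)(C)C | intermediate
22 | {3-[(tert-butyldimethylsilyl)oxy]prop-1-en-2-yl}lithium | [Li]C(=C)CO[Si](C)(C)C(C)(C)C | intermediate (not isolated)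
23 | 8β,9β-epoxy-3β,13-bis(TBSO)eremophila-1(10),11(12)-dien-7β-ol | C=C(CO[Si](C)(C)C(C)(C)C)[C@@]1(O)C[C@]2(C)C([C@@H]3O[C@@H]31)=CC[C@@H](O[Si](C)(C)C(C)(C)C)[C@H]2C | intermediate
24 | 3β,13-bis(TBSO)-7β-hydroxyeremophila-1(10),11(12)-dien-8-one | C=C(CO[Si](C)(C)C(C)(C)C)[C@@]1(O)C[C@]2(C)C(CC1=O)=CC[C@@H](O[Si](C)(C)C(C)(C)C)[C@H]2C | intermediate
25 | 3β,13-bis(TBSO)-7β-hydroxyeremophila-1,9,11(12)-trien-8-one | C=C(CO[Si](C)(C)C(C)(C)C)[C@@]1(O)C[C@]2(C)C(=CC1=O)C=C[C@@H](O[Si](C)(C)C(C)(C)C)[C@H]2C | intermediate
26 | 3β,7β,13-trihydroxyeremophila-1,9,11(12)-trien-8-one | C=C(CO)[C@@]1(O)C[C@]2(C)C(=CC1=O)C=C[C@@H](O)[C@H]2C | intermediate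
27 | 13-acetoxy-3β,7β-dihydroxyeremophila-1,9,11(12)-trien-8-one | C=C(COC(C)=O)[C@@]1(O)C[C@]2(C)C(=CC1=O)C=C[C@@H](O)[C@H]2C | intermediate
28 | (R)-2-methylbutanoic acid | CC[C@@H](C)C(=O)O | starting material
29 | (R)-2-methylbutan-1-ol | CC[C@@H](C)CO | intermediate
30 | (R)-2-methylbutanal | CC[C@@H](C)C=O | intermediate (not isolated)
31 | (E,4R)-2,4-dimethylhex-2-enal | CC[C@@H](C)/C=C(\C)C=O | intermediate
32 | ethyl (2E,4E,6R)-4,6-dimethylocta-2,4-dienoate | CCOC(=O)/C=C/C(C)=C/[C@H](C)CC | intermediate
33 | (2E,4E,6R)-4,6-dimethylocta-2,4-dienoic acid | OC(=O)/C=C/C(C)=C/[C@H](C)CC | intermediate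
34 | (3S,4S,5S,7S)-13-acetoxy-7-hydroxy-8-oxoeremophila-1,9,11(12)-trien-3-yl (2E,4E,6R)-4,6-dimethylocta-2,4-dienoate | C=C(COC(C)=O)[C@@]1(O)C[C@]2(C)C(=CC1=O)C=C[C@H](OC(=O)/C=C/C(C)=C/[C@H](C)CC)[C@H]2C | target

Total step count: 24. Longest linear sequence: 19 steps (steps 1–13, 15–19 and 24).

Steps most likely to fail

1. Step 4 (key step). C10 may racemize more slowly than the ring closes, or the catalyst may discriminate the two enantiomers poorly, so that 9 forms with low enantiomeric purity. The hindered C5 may also resist attack, so that reversible aldol closure or binding of the catalyst to the ethyl ketone takes over. Fallback with known chemistry: starting from 8, the ring is closed with an achiral base (KOt-Bu, t-BuOH/THF, 0 °C; enolate Michael addition, cis fusion enforced by the tether) to the racemic cis-dione F1. Its enantiomers are separated by preparative chromatography on a chiral stationary phase, and the (4S,5R,10R) enantiomer is 9, where the route is rejoined.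

2. Step 16. The π-allyl palladium alkoxide can collapse along more than one path (1,2-hydride shift, loss of a C2 hydrogen to a dienol, capture by the neighbouring hydroxyl), and the strained vinyl epoxide may decompose. A dienol or conjugated-enone by-product would still be carried on to 25 by DDQ in step 17. Fallback: starting from 23, reductive opening of the vinyl epoxide with SmI2 (THF/MeOH, −78 °C; electron transfer and protonation at C1) gives the allylic 7β,8β-diol F2. Oxidation of its secondary allylic hydroxyl (SO3·pyridine, DMSO, i-Pr2NEt) gives the conjugated 9-en-8-one F3. Dehydrogenation through the dienol (chloranil, t-BuOH, reflux) then gives 25, where the route is rejoined.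

3. Step 24. Activation of the hindered, pseudo-axial C3 hydroxyl may be slow, so that acyl transfer with retention, SN2′ attack at C1 or elimination towards C4 competes with clean inversion. Fallback: starting from 27, the inversion is run with the smaller and more acidic 2-(diethoxyphosphoryl)acetic acid (PPh3, DIAD, toluene) to give the 3α-phosphonoacetate F4. The dienoate is then built on the core by Horner–Wadsworth–Emmons olefination with enal 31 (LiCl, DBU, MeCN), which gives 34.

Further compounds
F1 | step 4 | racemic 4,5-dimethyl-cis-decalin-3,7-dione (9 together with its mirror image) | O=C1C[C@]2(C)[C@H](CC1)CCC(=O)[C@H]2C.O=C1C[C@@]2(C)[C@@H](CC1)CCC(=O)[C@@H]2C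
F2 | step 16 | 3β,13-bis(TBSO)eremophila-9,11(12)-diene-7β,8β-diol | C=C(CO[Si](C)(C)C(C)(C)C)[C@@]1(O)C[C@]2(C)C(=C[C@@H]1O)CC[C@@H](O[Si](C)(C)C(C)(C)C)[C@H]2C
F3 | step 16 | 3β,13-bis(TBSO)-7β-hydroxyeremophila-9,11(12)-dien-8-one | C=C(CO[Si](C)(C)C(C)(C)C)[C@@]1(O)C[C@]2(C)C(=CC1=O)CC[C@@H](O[Si](C)(C)C(C)(C)C)[C@H]2C
F4 | step 24 | 13-acetoxy-7β-hydroxy-8-oxoeremophila-1,9,11(12)-trien-3α-yl 2-(diethoxyphosphoryl)acetate | C=C(COC(C)=O)[C@@]1(O)C[C@]2(C)C(=CC1=O)C=C[C@H](OC(=O)CP(=O)(OCC)OCC)[C@H]2C
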